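## Retrosynthetic overview
1. Blepharocalyxin C (12) equals two molecules of the diarylheptanoid diol 7 minus H2O. The C3–C2′ and O5′–C1′ bonds are cut in one operation.
2. Forward: one monomer is ionised at C3 to a vinylogous p‑quinone methide. The 4‑oxystyrene of a second monomer attacks it through C2′, and O5′ closes the new p‑quinone methide. The tetrahydropyran is the only ring and is formed last.
3. The monomer is used as its tetra‑TES ether 8, so the chemistry is aprotic and the lost oxygen leaves as (Et3Si)2O.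
4. Diol 7 comes from raspberry ketone 1 and 4‑hydroxycinnamaldehyde 2 (C3–C4 bond) by a one‑pot asymmetric boron aldol and 1,3‑syn reduction.

Assumption: the presumed biosynthesis is the dehydrative union of two molecules of the co‑occurring (3S,5S)‑diol 7 via a vinylogous p‑quinone methide; C1–C7 = styryl unit, C1′–C7′ = pyran unit (oxane C2/C3/C4/C6 = C1′/C2′/C3′/C5′); 1 and 2 are catalogue chemicals.

## Route

Step 1
Reactants: 1 4-(4-hydroxyphenyl)butan-2-one; 2 (E)-3-(4-hydroxyphenyl)prop-2-enal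
Product: 7 (1E,3S,5S)-1,7-bis(4-hydroxyphenyl)hept-1-ene-3,5-diol, via O-TMS ketone 3 (not isolated), via O-TMS enal 4 (not isolated), via enol diisopinocampheylborinate 5 (not isolated), via boron aldolate 6 (not isolated)
Conditions: TMSCl, Et3N, Et2O, 0 °C (1 and 2 in separate flasks); 3 + (+)-Ipc2BCl, Et3N, 0 °C; add 4, −78 → −20 °C; LiBH4 (excess), −78 °C; H2O2, MeOH, pH 7 buffer, 0 °C
Reagents that add atoms: none
Why: In this Paterson-type reagent-controlled boron aldol, Ipc2BCl/Et3N enolises the methyl side of 3 and the (+)-Ipc ligands direct attack on the Si face of enal 4 (sets 3S, typically 75–85 % ee); external hydride then reduces the intact six-membered boron aldolate 6 (Narasaka–Prasad-type 1,3-syn reduction, sets 5S), and the transient aryl TMS ethers fall off in the buffered oxidative work-up.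

Step 2
Reactants: 7 (1E,3S,5S)-1,7-bis(4-hydroxyphenyl)hept-1-ene-3,5-diol
Product: 8 (1E,3S,5S)-3,5-bis(triethylsilyloxy)-1,7-bis[4-(triethylsilyloxy)phenyl]hept-1-ene
Conditions: TESCl (5 equiv), imidazole (8 equiv), CH2Cl2–DMF, 0 °C → rt; Et3N-deactivated silica
Reagents that add atoms: chlorotriethylsilane, CC[Si](Cl)(CC)CC
Why: Imidazole-promoted O-silylation (Corey protocol) in a basic medium keeps the labile 4-oxycinnamyl alcohol from ionising, touches no stereocentre and converts every O–H into a hindered aprotic silyl ether.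

Step 3
Reactants: 8 tetra-TES ether (two molecules: one becomes the electrophile and one is the nucleophile)
Product: 12 blepharocalyxin C, via O-silyl vinylogous quinone methide cation 9 (not isolated), via O-silyl quinone methide adduct 10 (not isolated), via hexakis-TES ether 11 (not isolated)
Conditions: Et3SiOTf (10 mol %), 2,6-di-tert-butyl-4-methylpyridine (10 mol %), 4 Å MS, CH2Cl2 (0.3 M), −78 → −50 °C; Et3N quench; then Et3N·3HF, THF, rt
Reagents that add atoms: none
Why: Proposed new method: Et3SiOTf silylates the doubly activated C3–OSiEt3 of one molecule of 8 and expels inert (Et3Si)2O, giving the W-shaped 1-aryl-3-alkylallyl cation 9 (an O-silylated vinylogous p-quinone methide) in a medium free of protic O-nucleophiles; the 4-silyloxystyrene of a second molecule, a far better π-nucleophile than any arene ring present, attacks the alkyl terminus C3, which is the usual regiochemistry of 1-aryl-3-alkylallyl cations because the styrene conjugation is kept; C2′ reacts on the face anti to C4′ with the allylic OSiEt3 "inside" (Houk model), so the bulky silyloxy group fills the sector that faces H-3 of the cation; the two π-systems stack synclinally and the cation face is chosen by polar 1,3-induction from C5–OSiEt3 (Evans-type, vinyl/OSi anti), and these two effects are matched for a homochiral pair and give 3S,2′R; O5′–SiEt3 closes adduct 10 anti across the E-alkene in a chair (aryl, side chain and arylethyl equatorial, 4-OSiEt3 axial), which sets 1′S with 2,6-cis/2,3-trans geometry and regenerates Et3SiOTf; the closest known reactions are Lewis-acid SN1 coupling of allyl or benzyl silyl ethers with π-nucleophiles (Mayr-type cation–alkene addition), acid dimerisation of anethole and isoeugenol, Noyori R3SiOTf/silyl-ether chemistry and electrophile-induced 6-endo etherification of 5-aryl-4-pentenols; fluoride then removes all six silyl groups without touching a stereocentre.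

## Compound list
1 | 4-(4-hydroxyphenyl)butan-2-one (raspberry ketone) | CC(=O)CCc1ccc(O)cc1 | starting material
2 | (E)-3-(4-hydroxyphenyl)prop-2-enal | O=C/C=C/c1ccc(O)cc1 | starting material
3 | 4-[4-(trimethylsilyloxy)phenyl]butan-2-one | CC(=O)CCc1ccc(O[Si](C)(C)C)cc1 | intermediate
4 | (E)-3-[4-(trimethylsilyloxy)phenyl]prop-2-enal | O=C/C=C/c1ccc(O[Si](C)(C)C)cc1 | intermediate
5 | methyl-side enol (+)-diisopinocampheylborinate of 3 | C=C(CCc1ccc(O[Si](C)(C)C)cc1)OB([C@H]1C[C@H]2C[C@@H]([C@@H]1C)C2(C)C)[C@H]1C[C@H]2C[C@@H]([C@@H]1C)C2(C)C | intermediate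
6 | (3S)-boron aldolate (O3–B(Ipc)2, C5 ketone) | C[Si](C)(C)Oc1ccc(/C=C/[C@@H](OB([C@H]2C[C@H]3C[C@@H]([C@@H]2C)C3(C)C)[C@H]2C[C@H]3C[C@@H]([C@@H]2C)C3(C)C)CC(=O)CCc2ccc(O[Si](C)(C)C)cc2)cc1 | intermediate
7 | (1E,3S,5S)-1,7-bis(4-hydroxyphenyl)hept-1-ene-3,5-diol (syn diol) | Oc1ccc(/C=C/[C@@H](O)C[C@@H](O)CCc2ccc(O)cc2)cc1 | intermediate
8 | tetra-TES ether of 7 | CC[Si](CC)(CC)Oc1ccc(/C=C/[C@@H](O[Si](CC)(CC)CC)C[C@@H](O[Si](CC)(CC)CC)CCc2ccc(O[Si](CC)(CC)CC)cc2)cc1 | intermediate
9 | (5S)-allyl cation triflate, O-silylated vinylogous p-quinone methide | CC[Si](CC)(CC)[O+]=C1C=CC(=C/C=C/C[C@@H](O[Si](CC)(CC)CC)CCc2ccc(O[Si](CC)(CC)CC)cc2)C=C1.[O-]S(=O)(=O)C(F)(F)F | intermediate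
10 | C3–C2′ bonded open-chain adduct, O-silylated p-quinone methide triflate (3S,5S,2′R,3′S,5′S) | CC[Si](CC)(CC)Oc1ccc(/C=C/[C@H](C[C@@H](O[Si](CC)(CC)CC)CCc2ccc(O[Si](CC)(CC)CC)cc2)[C@H](C=C2C=CC(=[O+][Si](CC)(CC)CC)C=C2)[C@@H](O[Si](CC)(CC)CC)C[C@@H](O[Si](CC)(CC)CC)CCc2ccc(O[Si](CC)(CC)CC)cc2)cc1.[O-]S(=O)(=O)C(F)(F)F | intermediate
11 | hexakis(triethylsilyl) ether of blepharocalyxin C | CC[Si](CC)(CC)Oc1ccc(/C=C/[C@H](C[C@@H](O[Si](CC)(CC)CC)CCc2ccc(O[Si](CC)(CC)CC)cc2)[C@@H]2[C@@H](c3ccc(O[Si](CC)(CC)CC)cc3)O[C@@H](CCc3ccc(O[Si](CC)(CC)CC)cc3)C[C@@H]2O[Si](CC)(CC)CC)cc1 | intermediate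
12 | blepharocalyxin C, (2S,3S,4S,6S)-3-[(1E,3S,5S)-5-hydroxy-1,7-bis(4-hydroxyphenyl)hept-1-en-3-yl]-2-(4-hydroxyphenyl)-6-[2-(4-hydroxyphenyl)ethyl]oxan-4-ol | Oc1ccc(/C=C/[C@H](C[C@@H](O)CCc2ccc(O)cc2)[C@@H]2[C@@H](c3ccc(O)cc3)O[C@@H](CCc3ccc(O)cc3)C[C@@H]2O)cc1 | target

## Step count and risks
Total step count: 3. Longest linear sequence: 3 (both halves come from the same compound 8).

**Step 3 (highest risk).**
- Degenerate exchange between cation 9 and the allylic silyl ether of unreacted 8 can epimerise C3′. That would lead to the 4‑epimer of the target.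
- If this exchange is fast, the syn isomer should still react faster. It alone can place the OSiEt3 group in the sector that faces H‑3 of the cation.
- Selectivity at C3 may be modest. Attack at C1 of the cation and further alkylation of the product styrene lower the yield, which I expect to be 25–40 % after HPLC.
- Heterochiral dimers from the minor enantiomer of 7 are separable diastereomers, so the ee of 12 rises above that of 7.
- Fallback (sets out from 7, uses 8, returns at 12): remove the ionisable centre from the nucleophile.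
  - DDQ in dioxane oxidises only the 4‑hydroxycinnamyl alcohol of 7 to (S,E)-5-hydroxy-1,7-bis(4-hydroxyphenyl)hept-1-en-3-one F1.
  - TESCl/imidazole gives its tris‑TES ether F2.
  - With catalytic Et3SiOTf at −78 °C, F2 closes by silyl‑transfer oxa‑Michael addition. This is still the O5′→C1′ ring closure and gives the regiodefined 2,6‑cis enol silane F3.
  - F3 is roughly 10^4 times more nucleophilic than a styrene. It captures cation 9, made from one equivalent of 8, to give the tetrahydropyran‑4‑one F4.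
  - DBU equilibrates C2′ and C1′ to the all‑equatorial ketone.
  - L‑Selectride attacks equatorially to give the axial 4‑alcohol, pentakis‑TES ether F5. Et3N·3HF then gives 12.

**Step 1.**
- Methyl‑ketone Ipc enolates give only moderate ee. The 4‑oxycinnamyl aldolate can also dehydrate to the dienone.
- Fallback (sets out from 1 and 2, returns at 7): replace the aldol addition by condensation followed by asymmetric formal hydration.
  - Pyrrolidine/AcOH condenses 1 with 2 to (4E,6E)-1,7-bis(4-hydroxyphenyl)hepta-4,6-dien-3-one F6.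
  - Cu‑catalysed enantioselective 1,4‑borylation (B2pin2, chiral bipyridine‑diol/Cu(OH)2 in water, using the ligand enantiomer that gives S) gives the allyl boronate (5S,6E)-1,7-bis(4-hydroxyphenyl)-5-(pinacolboryl)hept-6-en-3-one F7.
  - NaBO3 oxidises it with retention to (5S,6E)-5-hydroxy-1,7-bis(4-hydroxyphenyl)hept-6-en-3-one F8.
  - Et2BOMe/NaBH4 at −78 °C gives 7.

**Step 2.**
- The C3–O bond of 8 is so labile that material may be lost on isolation, and traces of acid spoil the next step.
- Fallback (sets out from 7, returns at 12): drop silicon altogether and dimerise the free polyphenol under hydrogen‑bond catalysis.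
  - Diphenyl phosphate (10 mol %, MeCN–CH2Cl2, 0 °C) dehydrates 7 to the neutral vinylogous p‑quinone methide F9.
  - In the stacked head‑to‑head transition state one phosphoric acid bridges the carbonyl oxygen of F9 and the phenol OH of the attacking styrene of a second 7.
  - The p‑quinone methide adduct F10 is closed reversibly by O5′ to 12.
  - The price is faster C3′ epimerisation of 7 through water return.

## Further compounds
F1 | step 3 | (S,E)-5-hydroxy-1,7-bis(4-hydroxyphenyl)hept-1-en-3-one | Oc1ccc(/C=C/C(=O)C[C@@H](O)CCc2ccc(O)cc2)cc1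
F2 | step 3 | tris-TES ether of F1 | CC[Si](CC)(CC)Oc1ccc(/C=C/C(=O)C[C@@H](O[Si](CC)(CC)CC)CCc2ccc(O[Si](CC)(CC)CC)cc2)cc1
F3 | step 3 | 2,6-cis 4-(triethylsilyloxy)-3,6-dihydro-2H-pyran enol silane | CC[Si](CC)(CC)OC1=C[C@@H](c2ccc(O[Si](CC)(CC)CC)cc2)O[C@@H](CCc2ccc(O[Si](CC)(CC)CC)cc2)C1
F4 | step 3 | all-equatorial 2,3,6-trisubstituted tetrahydropyran-4-one, pentakis-TES | CC[Si](CC)(CC)Oc1ccc(/C=C/[C@H](C[C@@H](O[Si](CC)(CC)CC)CCc2ccc(O[Si](CC)(CC)CC)cc2)[C@@H]2[C@@H](c3ccc(O[Si](CC)(CC)CC)cc3)O[C@@H](CCc3ccc(O[Si](CC)(CC)CC)cc3)CC2=O)cc1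
F5 | step 3 | pentakis-TES ether of blepharocalyxin C with free axial 4-OH | CC[Si](CC)(CC)Oc1ccc(/C=C/[C@H](C[C@@H](O[Si](CC)(CC)CC)CCc2ccc(O[Si](CC)(CC)CC)cc2)[C@@H]2[C@@H](c3ccc(O[Si](CC)(CC)CC)cc3)O[C@@H](CCc3ccc(O[Si](CC)(CC)CC)cc3)C[C@@H]2O)cc1
F6 | step 1 | (4E,6E)-1,7-bis(4-hydroxyphenyl)hepta-4,6-dien-3-one | O=C(CCc1ccc(O)cc1)/C=C/C=C/c1ccc(O)cc1
F7 | step 1 | (5S,6E)-1,7-bis(4-hydroxyphenyl)-5-(pinacolboryl)hept-6-en-3-one | Oc1ccc(/C=C/[C@@H](B2OC(C)(C)C(C)(C)O2)CC(=O)CCc2ccc(O)cc2)cc1
F8 | step 1 | (5S,6E)-5-hydroxy-1,7-bis(4-hydroxyphenyl)hept-6-en-3-one | Oc1ccc(/C=C/[C@@H](O)CC(=O)CCc2ccc(O)cc2)cc1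
F9 | step 2 | neutral vinylogous p-quinone methide from 7 | O=C1C=CC(=C/C=C/C[C@@H](O)CCc2ccc(O)cc2)C=C1
F10 | step 2 | neutral p-quinone methide adduct (C3–C2′ bonded, ring still open) | Oc1ccc(/C=C/[C@H](C[C@@H](O)CCc2ccc(O)cc2)[C@H](C=C2C=CC(=O)C=C2)[C@@H](O)C[C@@H](O)CCc2ccc(O)cc2)cc1
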